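The trap in this flask is to lay a ruler along the left-handed product and carry it to the asked time, although the left-handed substrate feeding it thins out; so you count half-lives instead, taking the clocks in order of speed.

| setting | Friday's | Sunday's | Thursday's | south | south-west |
|---|---|---|---|---|---|
| left-handed substrate | 0.10 M | 0.10 M | 0.10 M | 0.10 M | 0.10 M |
| right-handed substrate | 0.10 M | 0.10 M | 0.10 M | 0.10 M | 0.10 M |
| solid reagent | 0.15 M | 0.16 M | 0.19 M | 0.220 M | 0.120 M |
| temperature | 2 °C | 19 °C | 2 °C | 25 °C | −5 °C |
| remark | run made earlier | run made earlier | run made earlier |  |  |
| time |  |  |  | 30 h | 100 h |

| Friday's: time / h | Friday's: left-handed product / % | Sunday's: time / h | Sunday's: left-handed product / % | Thursday's: time / h | Thursday's: left-handed product / % |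
|---|---|---|---|---|---|
| 25.0 | 8 | 4.00 | 1 | 12.0 | 6 |
| 50.0 | 16 | 10.0 | 15 | 30.0 | 11 |
| 72.0 | 20 | 20.0 | 23 | 60.0 | 18 |
| 96.0 | 26 | 30.0 | 31 | 96.0 | 26 |

(each reading ± 2 percentage points)

* the flask that ends with the higher amount of left-handed product, in percent of the left-handed substrate and right-handed substrate together charged, or "neither" when 2 percentage points or less lies between them (south / south-west / neither)
* final left-handed product, as a percentage of the left-handed substrate and right-handed substrate together charged, in south
* final left-handed product, as a percentage of the left-handed substrate and right-handed substrate together charged, in south-west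

- partner is single-handed; left-handed substrate and right-handed substrate are mirror images of each other, charged as a racemate, each of them at the stated concentration
- given per volume of solution although it is solid: solid reagent
- the numbers in the tables scatter by 2 percentage points (one standard deviation)
- at the start none of the solid reagent is in solution
- the handed part of partner does not stay in what it makes, so the products of the two hands are mirror images too

1. Start-up: Sunday's run reads 1% at 4.00 h but 15% at 10.0 h, which I read as solid reagent first putting partner into solution.

2. Supply: Friday's and Thursday's runs, at one temperature with 0.15 M and 0.19 M of solid reagent, both read 26% at 96.0 h, so I hold c(partner) steady while solid remains, which makes the left-handed substrate pseudo-first-order.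

3. Half-life: the left-handed substrate is half of the charge, and I assume that the left-handed product comes from it and that nothing else takes it, so you double each reading to get the fraction of it used. Sunday's last reading then gives 21.5 h and Friday's gives 90.7 h, an apparent activation energy of 56.6 kJ/mol. Moved to the flask's temperature, the half-life of the left-handed substrate is 13.4 h in south and 173 h in south-west.

4. Count: south has 2.24 half-lives, which gives 39.3% left-handed product. South-west has 0.578, which gives 16.5%. So I choose south.

5. Solid: even with the right-handed substrate taken at the same pace, south needs 0.157 M of its 0.220 M, and south-west needs 0.0660 M of its 0.120 M.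

The forecast, holding that "The left-handed product grows almost linearly with time", gives south, 39% and 16%, the last lower than mine.

The flask gives south, with 42.3% in south and 14.0% in south-west.

    partner + right-handed substrate → right-handed product (k = 0.847 /M/h, Ea = 62.0 kJ/mol)
    solid reagent ⇌ partner, rate k2*(cs2 - [partner]) while solid is left; crystals form when [partner] > cs2 (solubility = 44.0 mM, k = 0.664 /h)
    left-handed substrate ⇌ achiral form (K = 0.160, k = 0.0323 /h, Ea = 104 kJ/mol, ΔH = −6.00 kJ/mol)
    partner + left-handed substrate → left-handed product (k = 1.76 /M/h, Ea = 69.0 kJ/mol)
    right-handed substrate ⇌ achiral form (K = 0.160, k = 0.0323 /h, Ea = 104 kJ/mol, ΔH = −6.00 kJ/mol)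
    (constants at 25 °C)

In south, partner is made 1.07 times as fast as it is used at 30.0 h, and c(partner) stands at 0.0365 M at 15.0 h and 0.0398 M at 30.0 h, with 18.7% of the solid reagent's charge still undissolved. Counted over the 30 h, 13.4 h leaves 21.2% of the left-handed substrate's charge, and south holds 20% of it; but doubled, 42.3% plus that 20% comes to 105% of that charge, so the assumption of step 3 does not hold in south, where the scheme links the two hands through the achiral form.

On the flask south left until 8.0 h, 13.4 h counts 0.597 half-lives, which gives 16.9% left-handed product. The computed flask holds 15.7%.

All runs are simulated on assumed constants; scatter was added.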